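Ring A (C1–C5, C10) is not assembled as a cyclohexane: its C3(=O)–C4(CH3)2–C5 segment is created by a one-carbon ring enlargement of a trans-fused cyclopentanol (C1, C2, C3, C5, C10) that carries an isopropenyl group on the carbinol carbon C3. Cobalt-catalysed hydrogen-atom transfer to the isopropenyl group, oxidation to the C4 cation and 1,2-shift of C5 from C3 to C4 (semipinacol) give in one operation the six-membered ring A, the quaternary gem-dimethyl C4 and the C3 carbonyl, exploiting the oxygen-bearing C3 next to the quaternary C4 in ring A. The precursor comes from cis-jasmone by CBS reduction, Ireland–Claisen chirality transfer to C10, ring-closing metathesis (ring B) and hydroboration.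

Key step: step 11

Remark: locants are those of the drimane skeleton of the target (ring A = C1–C5 and C10; ring B = C5–C10; C11 = the OCH2 carbon on C9; C12 = the methyl on C8); β is the face of the C10 methyl and α the opposite face; the same locants are kept for the five-membered-ring intermediates, in which C4 is absent and C3 is bonded to C5; the acyl group is read as the angelate and the C3 oxygen as α (axial), as the SMILES shows.

Step 1
Reactants: 1 cis-jasmone
Product: 2 (1R)-3-methyl-2-[(2Z)-pent-2-en-1-yl]cyclopent-2-en-1-ol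
Conditions: (S)-2-methyl-CBS-oxazaborolidine [(S)-1-methyl-3,3-diphenyltetrahydro-1H,3H-pyrrolo[1,2-c][1,3,2]oxazaborole, C18H20BNO] (10 mol %), catecholborane, toluene, −78 °C
Reagents that add atoms: none
Why: Corey–Bakshi–Shibata reduction, in which the catalyst treats the fully substituted alkene carbon as the large and the ring CH2 as the small carbonyl substituent and so should deliver hydride to one face to set the (R)-carbinol centre, while catecholborane at −78 °C leaves the side-chain alkene alone.

Step 2
Reactants: 2 (1R)-3-methyl-2-[(2Z)-pent-2-en-1-yl]cyclopent-2-en-1-ol; 3 3-methylbut-2-enoyl chloride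
Product: 4 (1R)-3-methyl-2-[(2Z)-pent-2-en-1-yl]cyclopent-2-en-1-yl 3-methylbut-2-enoate
Conditions: Et3N, DMAP (cat.), CH2Cl2, 0 °C
Reagents that add atoms: 3-methylbut-2-enoyl chloride, CC(C)=CC(=O)Cl
Why: DMAP-catalysed acylation of the secondary allylic alcohol touches no stereocentre, and any deconjugated 3-methylbut-3-enoate formed through the vinylketene gives the same dienolate in step 3.

Step 3
Reactants: 4 (1R)-3-methyl-2-[(2Z)-pent-2-en-1-yl]cyclopent-2-en-1-yl 3-methylbut-2-enoate
Product: 7 3-methyl-2-{(1R)-1-methyl-2-[(2Z)-pent-2-en-1-yl]cyclopent-2-en-1-yl}but-3-enoic acid (C2 epimers), via silyl ketene acetal 5 (not isolated), via trimethylsilyl ester 6 (not isolated)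
Conditions: LDA (LiN(i-C3H7)2), THF–DMPU, −78 °C; Me3SiCl; −78 → 50 °C; aq. HCl
Reagents that add atoms: none
Why: Ireland–Claisen rearrangement, in which γ-deprotonation and O-silylation give the dienyl ketene acetal and the suprafacial [3,3] shift forms the C9–C10 bond on the face that carried the C3–O bond, so that the (R)-carbinol is translated into the quaternary C10 (methyl β) while the ring alkene moves to C3=C5; C9 is expected as an epimer mixture that step 6 corrects.

Step 4
Reactants: 7 3-methyl-2-{(1R)-1-methyl-2-[(2Z)-pent-2-en-1-yl]cyclopent-2-en-1-yl}but-3-enoic acid (C2 epimers)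
Product: 8 methyl 3-methyl-2-{(1R)-1-methyl-2-[(2Z)-pent-2-en-1-yl]cyclopent-2-en-1-yl}but-3-enoate (C2 epimers)
Conditions: MeI, K2CO3, DMF, rt
Reagents that add atoms: iodomethane, CI
Why: SN2 O-alkylation of the carboxylate under mild base protects the acid for the later borane and peracid steps without touching the alkenes or C10.

Step 5
Reactants: 8 methyl 3-methyl-2-{(1R)-1-methyl-2-[(2Z)-pent-2-en-1-yl]cyclopent-2-en-1-yl}but-3-enoate (C2 epimers)
Product: 9 methyl (7aR)-6,7a-dimethyl-2,4,7,7a-tetrahydro-1H-indene-7-carboxylate (C7 epimers)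
Conditions: second-generation Grubbs catalyst [RuCl2(=CHPh)(PCy3)(H2IMes), C46H65Cl2N2PRu] (5 mol %), CH2Cl2, 40 °C
Reagents that add atoms: none
Why: Ring-closing metathesis between the isopropenyl group and the (Z)-pentenyl chain closes six-membered ring B as the trisubstituted C7=C8 alkene with loss of but-1-ene, the trisubstituted ring alkene C3=C5 being inert to the catalyst.

Step 6
Reactants: 9 methyl (7aR)-6,7a-dimethyl-2,4,7,7a-tetrahydro-1H-indene-7-carboxylate (C7 epimers)
Product: 11 methyl 6,7a-dimethyl-2,4,7,7a-tetrahydro-1H-indene-7-carboxylate [10β-CH3; 9β-CO2CH3; 9α-H], via lithium dienolate 10 (not isolated)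
Conditions: LDA (LiN(i-C3H7)2), THF, −78 → −20 °C; then AcOH, −78 °C
Reagents that add atoms: none
Why: Kinetic α-protonation of an extended ester enolate: both C9 epimers give one planar dienolate, which should be protonated at C9 from the α face, anti to the pseudo-axial C10 methyl, leaving the ester β and the alkene at C7=C8.

Step 7
Reactants: 11 methyl 6,7a-dimethyl-2,4,7,7a-tetrahydro-1H-indene-7-carboxylate [10β-CH3; 9β-CO2CH3; 9α-H]
Product: 13 methyl 1-hydroxy-3a,5-dimethyl-2,3,3a,4,7,7a-hexahydro-1H-indene-4-carboxylate [3α-OH; 5α-H; 10β-CH3; 9β-CO2CH3], via B-alkyl-9-borabicyclononane 12 (not isolated)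
Conditions: 9-BBN, THF, 0 °C → rt; then H2O2, aq. NaOAc, 0 °C
Reagents that add atoms: hydrogen peroxide, OO
Why: Brown hydroboration–oxidation, in which 9-BBN adds to a trisubstituted cyclopentene much faster than to a trisubstituted cyclohexene and places boron on C3 and hydrogen on C5 syn from the α face opposite the angular methyl, which sets the trans ring fusion (5α-H) and, after oxidation with retention, the 3α-hydroxyl.

Step 8
Reactants: 13 methyl 1-hydroxy-3a,5-dimethyl-2,3,3a,4,7,7a-hexahydro-1H-indene-4-carboxylate [3α-OH; 5α-H; 10β-CH3; 9β-CO2CH3]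
Product: 14 methyl 5,6-epoxy-1-hydroxy-3a,5-dimethyloctahydro-1H-indene-4-carboxylate [3α-OH; 5α-H; 10β-CH3; 9β-CO2CH3; 7α,8α-epoxide]
Conditions: mCPBA, NaHCO3, CH2Cl2, 0 °C
Reagents that add atoms: 3-chloroperoxybenzoic acid, O=C(OO)c1cccc(Cl)c1
Why: Prilezhaev epoxidation of the only alkene from the α face, anti to the axial C10 methyl and the 9β-ester, fixes the C8–O bond as α and the C8 methyl as β.

Step 9
Reactants: 14 methyl 5,6-epoxy-1-hydroxy-3a,5-dimethyloctahydro-1H-indene-4-carboxylate [3α-OH; 5α-H; 10β-CH3; 9β-CO2CH3; 7α,8α-epoxide]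
Product: 15 methyl 5,6-epoxy-3a,5-dimethyl-1-oxooctahydro-1H-indene-4-carboxylate [5α-H; 10β-CH3; 9β-CO2CH3; 7α,8α-epoxide]
Conditions: TPAP [tetrapropylammonium perruthenate, (C3H7)4N RuO4] (5 mol %), NMO, 4 Å MS, CH2Cl2, rt
Reagents that add atoms: none
Why: Ley–Griffith oxidation is neutral, so the epimerisable ring-fusion hydrogen at C5 of the trans-hydrindanone, the epoxide and the ester should be untouched.

Step 10
Reactants: 15 methyl 5,6-epoxy-3a,5-dimethyl-1-oxooctahydro-1H-indene-4-carboxylate [5α-H; 10β-CH3; 9β-CO2CH3; 7α,8α-epoxide]; 16 isopropenylmagnesium bromide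
Product: 17 methyl 5,6-epoxy-1-hydroxy-3a,5-dimethyl-1-(prop-1-en-2-yl)octahydro-1H-indene-4-carboxylate [3β-OH; 5α-H; 10β-CH3; 9β-CO2CH3; 7α,8α-epoxide]
Conditions: LaCl3·2LiCl, THF, −78 → −40 °C
Reagents that add atoms: isopropenylmagnesium bromide, CC(=C)[Mg]Br
Why: Lanthanum chloride–promoted Grignard 1,2-addition suppresses enolisation of the ketone and spares the hindered ester and the epoxide at low temperature; attack from the α face should give the 3β-alcohol, but the C3 configuration is irrelevant because C3 becomes the carbonyl carbon in step 11.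

Step 11
Reactants: 17 methyl 5,6-epoxy-1-hydroxy-3a,5-dimethyl-1-(prop-1-en-2-yl)octahydro-1H-indene-4-carboxylate [3β-OH; 5α-H; 10β-CH3; 9β-CO2CH3; 7α,8α-epoxide]
Product: 18 methyl 7α,8α-epoxy-3-oxodriman-11-oate
Conditions: Co(salen) catalyst [N,N′-bis(3,5-di-tert-butylsalicylidene)ethylenediaminocobalt, Co(C32H46N2O2), divalent cobalt] (5 mol %), N-fluoro-2,4,6-trimethylpyridinium triflate, PhSiH3, CH2Cl2–acetone, 0 °C → rt
Reagents that add atoms: none
Why: A trivalent cobalt hydride, formed from the divalent salen complex, the N-fluoropyridinium oxidant and the silane, transfers a hydrogen atom to the terminal CH2 of the isopropenyl group, the tertiary C4 radical is captured and oxidised by cobalt to a cationic C4 electrophile next to the carbinol C3, and the ring bond C3–C5 shifts to C4 while C3–O becomes the carbonyl (radical–polar crossover semipinacol rearrangement). The closest known reaction type is the cobalt-salen-catalysed hydrogen-atom-transfer semipinacol ring expansion of tertiary allylic alcohols, the neutral counterpart of the pinacol conversion of 1-(2-hydroxypropan-2-yl)cyclopentanol into 2,2-dimethylcyclohexanone. No ring is closed in the usual sense: the cyclopentane C1–C2–C3–C5–C10 is enlarged by insertion of C4 between C3 and C5 (1,2-alkyl shift), which gives six-membered ring A with C4 as the new quaternary, non-stereogenic gem-dimethyl carbon. No new stereocentre is created: C5 migrates with retention, so the trans fusion set in step 7 becomes the trans-decalin (5α-H, 10β-CH3), and the C3 carbinol centre is erased. The step needs migration of C5 and not of C2, which the higher migratory aptitude of the more substituted, more electron-rich carbon should secure, and it needs chemoselectivity, which is built in because the isopropenyl group is the only alkene left and the neutral conditions should spare the epoxide and the ester.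

Step 12
Reactants: 18 methyl 7α,8α-epoxy-3-oxodriman-11-oate
Product: 20 drimane-3α,8α,11-triol, via hydroxy epoxy ester 19 (not isolated)
Conditions: L-Selectride (LiBH(sec-C4H9)3), THF, −78 → 0 °C; then LiAlH4, 0 → 65 °C
Reagents that add atoms: none
Why: The bulky trialkylborohydride attacks the 4,4-dimethyl-3-ketone along the equatorial trajectory to give the axial 3α-alcohol, and LiAlH4 then reduces the ester to the C11 carbinol and opens the trisubstituted epoxide by hydride attack at the less substituted C7, which leaves the tertiary 8α-hydroxyl with its configuration intact.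

Step 13
Reactants: 20 drimane-3α,8α,11-triol; 21 umbelliferone
Product: 22 11-[(2-oxo-2H-chromen-7-yl)oxy]drimane-3α,8α-diol
Conditions: PPh3, DIAD, THF, 0 °C → rt
Reagents that add atoms: umbelliferone, Oc1ccc2ccc(=O)oc2c1
Why: Mitsunobu etherification, in which only the primary C11 hydroxyl forms an alkoxyphosphonium ion that the acidic phenol can displace, the axial neopentylic 3α-hydroxyl and the tertiary 8α-hydroxyl being inert, and no stereocentre is involved.

Step 14
Reactants: 22 11-[(2-oxo-2H-chromen-7-yl)oxy]drimane-3α,8α-diol; 23 angelic acid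
Product: 25 8α-hydroxy-11-[(2-oxo-2H-chromen-7-yl)oxy]driman-3α-yl (2Z)-2-methylbut-2-enoate (CNP0189964.4), via mixed anhydride 24 (not isolated)
Conditions: 2,4,6-trichlorobenzoyl chloride, Et3N, toluene, rt; then 22, 80 °C
Reagents that add atoms: angelic acid, C/C=C(/C)C(=O)O
Why: Yamaguchi esterification through the mixed anhydride, run without a nucleophilic amine catalyst so that the (Z)-alkene is not isomerised by reversible conjugate addition, should acylate the secondary 3α-hydroxyl while the tertiary 8α-hydroxyl is too hindered to react.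

Compound list
1 | cis-jasmone, 3-methyl-2-[(2Z)-pent-2-en-1-yl]cyclopent-2-en-1-one | CC/C=C\CC1=C(C)CCC1=O | starting material
2 | (1R)-3-methyl-2-[(2Z)-pent-2-en-1-yl]cyclopent-2-en-1-ol | CC/C=C\CC1=C(C)CC[C@H]1O | intermediate
3 | 3-methylbut-2-enoyl chloride | CC(C)=CC(=O)Cl | starting material
4 | (1R)-3-methyl-2-[(2Z)-pent-2-en-1-yl]cyclopent-2-en-1-yl 3-methylbut-2-enoate | CC/C=C\CC1=C(C)CC[C@H]1OC(=O)C=C(C)C | intermediate
5 | silyl ketene acetal, 3-methyl-1-{[(1R)-3-methyl-2-[(2Z)-pent-2-en-1-yl]cyclopent-2-en-1-yl]oxy}-1-(trimethylsilyloxy)buta-1,3-diene (not isolated) | CC/C=C\CC1=C(C)CC[C@H]1OC(O[Si](C)(C)C)=CC(C)=C | intermediate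
6 | trimethylsilyl 3-methyl-2-{(1R)-1-methyl-2-[(2Z)-pent-2-en-1-yl]cyclopent-2-en-1-yl}but-3-enoate, C2 epimers (not isolated) | C=C(C)C(C(=O)O[Si](C)(C)C)[C@@]1(C)CCC=C1C/C=C\CC | intermediate
7 | 3-methyl-2-{(1R)-1-methyl-2-[(2Z)-pent-2-en-1-yl]cyclopent-2-en-1-yl}but-3-enoic acid, C2 epimers | C=C(C)C(C(=O)O)[C@@]1(C)CCC=C1C/C=C\CC | intermediate
8 | methyl 3-methyl-2-{(1R)-1-methyl-2-[(2Z)-pent-2-en-1-yl]cyclopent-2-en-1-yl}but-3-enoate, C2 epimers | C=C(C)C(C(=O)OC)[C@@]1(C)CCC=C1C/C=C\CC | intermediate
9 | methyl (7aR)-6,7a-dimethyl-2,4,7,7a-tetrahydro-1H-indene-7-carboxylate, C7 epimers (alkenes C3=C5 and C7=C8 in target locants) | COC(=O)C1C(C)=CCC2=CCC[C@]12C | intermediate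
10 | lithium dienolate of 9 (not isolated) | COC(O[Li])=C1C(C)=CCC2=CCC[C@]12C | intermediate
11 | methyl 6,7a-dimethyl-2,4,7,7a-tetrahydro-1H-indene-7-carboxylate, ester cis to the angular methyl [10β-CH3; 9β-CO2CH3; 9α-H] | COC(=O)[C@H]1C(C)=CCC2=CCC[C@]12C | intermediate
12 | B-alkyl-9-borabicyclo[3.3.1]nonane from 11, boron on C3 α, hydrogen on C5 α (not isolated) | COC(=O)[C@H]1C(C)=CC[C@H]2[C@H](B3C4CCCC3CCC4)CC[C@]12C | intermediate
13 | methyl 1-hydroxy-3a,5-dimethyl-2,3,3a,4,7,7a-hexahydro-1H-indene-4-carboxylate [3α-OH; 5α-H; 10β-CH3; 9β-CO2CH3; trans ring fusion; 7-ene] | COC(=O)[C@H]1C(C)=CC[C@H]2[C@H](O)CC[C@]12C | intermediate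
14 | methyl 5,6-epoxy-1-hydroxy-3a,5-dimethyloctahydro-1H-indene-4-carboxylate [3α-OH; 5α-H; 10β-CH3; 9β-CO2CH3; 7α,8α-epoxide] | COC(=O)[C@H]1[C@]3(C)O[C@@H]3C[C@H]2[C@H](O)CC[C@]12C | intermediate
15 | methyl 5,6-epoxy-3a,5-dimethyl-1-oxooctahydro-1H-indene-4-carboxylate [5α-H; 10β-CH3; 9β-CO2CH3; 7α,8α-epoxide] | COC(=O)[C@H]1[C@]3(C)O[C@@H]3C[C@H]2C(=O)CC[C@]12C | intermediate
16 | isopropenylmagnesium bromide | CC(=C)[Mg]Br | starting material
17 | methyl 5,6-epoxy-1-hydroxy-3a,5-dimethyl-1-(prop-1-en-2-yl)octahydro-1H-indene-4-carboxylate [3β-OH; isopropenyl α; 5α-H; 10β-CH3; 9β-CO2CH3; 7α,8α-epoxide] | COC(=O)[C@H]1[C@]3(C)O[C@@H]3C[C@H]2[C@](O)(C(C)=C)CC[C@]12C | intermediate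
18 | methyl 7α,8α-epoxy-3-oxodriman-11-oate (trans-decalin; 4,4,8,10-tetramethyl; 5α-H; 10β-CH3; 9β-CO2CH3) | COC(=O)[C@H]1[C@]3(C)O[C@@H]3C[C@H]2C(C)(C)C(=O)CC[C@]12C | intermediate
19 | methyl 7α,8α-epoxy-3α-hydroxydriman-11-oate (not isolated) | COC(=O)[C@H]1[C@]3(C)O[C@@H]3C[C@H]2C(C)(C)[C@H](O)CC[C@]12C | intermediate
20 | drimane-3α,8α,11-triol | OC[C@H]1[C@](C)(O)CC[C@H]2C(C)(C)[C@H](O)CC[C@]12C | intermediate
21 | umbelliferone, 7-hydroxy-2H-chromen-2-one | Oc1ccc2ccc(=O)oc2c1 | starting material
22 | 11-[(2-oxo-2H-chromen-7-yl)oxy]drimane-3α,8α-diol | O(C[C@H]1[C@](C)(O)CC[C@H]2C(C)(C)[C@H](O)CC[C@]12C)c1ccc2ccc(=O)oc2c1 | intermediate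
23 | angelic acid, (2Z)-2-methylbut-2-enoic acid | C/C=C(/C)C(=O)O | starting material
24 | angelic 2,4,6-trichlorobenzoic anhydride (not isolated) | C/C=C(/C)C(=O)OC(=O)c1c(Cl)cc(Cl)cc1Cl | intermediate
25 | 8α-hydroxy-11-[(2-oxo-2H-chromen-7-yl)oxy]driman-3α-yl (2Z)-2-methylbut-2-enoate, CNP0189964.4 | C/C=C(/C)C(=O)O[C@@H]1CC[C@]2(C)[C@@H](COc3ccc4ccc(=O)oc4c3)[C@](C)(O)CC[C@H]2C1(C)C | target

Total step count: 14. Longest linear sequence: 14 steps (1 → 25).

Steps most likely to fail

Step 11 (ring enlargement). What may go wrong: the tertiary C4 radical takes up a second hydrogen atom instead of being oxidised, or the C4 cation is captured by the C3 hydroxyl (spiro-oxirane formation) or loses a proton before the 1,2-shift, or the cationic cobalt species opens the 7,8-epoxide. The fallback sets out from ketone 15 and uses the selenium-based one-carbon ring enlargement of ketones, which generates the same C4 electrophile by heterolysis of a C–Se bond. Acetone and benzeneselenol (ZnCl2, CH2Cl2) give 2,2-bis(phenylselanyl)propane F1. n-C4H9Li in THF at −78 °C cleaves one C–Se bond to give 2-lithio-2-(phenylselanyl)propane F2. Addition of F2 to 15 gives the β-hydroxy selenide F3. AgBF4 on alumina in CH2Cl2 then ionises the C–Se bond, and the same shift of C5 from C3 to C4 should deliver 18, where the route is rejoined.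

Step 13 (aryl ether). What may go wrong: substitution at the doubly β-branched C11 alkoxyphosphonium centre is slow, so that alkylation of the hydrazide, elimination or intramolecular capture by the 8-hydroxyl takes over. The fallback sets out from triol 20 and forms the C11–O–aryl bond from the aryl side by palladium-catalysed C–O cross-coupling with commercially available 7-bromocoumarin ([Pd(C3H5)Cl]2, RockPhos, Cs2CO3, toluene, 90 °C). This coupling is selective for primary alcohols and needs no substitution at C11. It gives 22 directly, where the route is rejoined; the fallback makes no new compound (F0).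

Step 3 (Ireland–Claisen rearrangement). What may go wrong: the dienyl ketene acetal loses the allylic carboxylate (ionisation and elimination to a cyclopentadiene) or is C-silylated, or the [3,3] shift onto the fully substituted C10 is too slow. The fallback sets out from alcohol 2 and transfers only an acetate unit. A Johnson–Claisen rearrangement with trimethyl orthoacetate (propionic acid cat., 140 °C) should give methyl 2-{(1R)-1-methyl-2-[(2Z)-pent-2-en-1-yl]cyclopent-2-en-1-yl}acetate F4 with the same chirality transfer. Aldol addition to acetone (LDA, THF, −78 °C) gives the β-hydroxy ester F5. Dehydration toward the methyl groups (SOCl2, pyridine, 0 °C) gives 8, where the route is rejoined.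

Further compounds
F1 | step 11 | 2,2-bis(phenylselanyl)propane | CC(C)([Se]c1ccccc1)[Se]c1ccccc1
F2 | step 11 | 2-lithio-2-(phenylselanyl)propane | [Li]C(C)(C)[Se]c1ccccc1
F3 | step 11 | methyl 5,6-epoxy-1-hydroxy-3a,5-dimethyl-1-[2-(phenylselanyl)propan-2-yl]octahydro-1H-indene-4-carboxylate | COC(=O)[C@H]1[C@]3(C)O[C@@H]3C[C@H]2C(O)(C(C)(C)[Se]c4ccccc4)CC[C@]12C
F0 | step 13 | none | none
F4 | step 3 | methyl 2-{(1R)-1-methyl-2-[(2Z)-pent-2-en-1-yl]cyclopent-2-en-1-yl}acetate | COC(=O)C[C@@]1(C)CCC=C1C/C=C\CC
F5 | step 3 | methyl 3-hydroxy-3-methyl-2-{(1R)-1-methyl-2-[(2Z)-pent-2-en-1-yl]cyclopent-2-en-1-yl}butanoate | COC(=O)C(C(C)(C)O)[C@@]1(C)CCC=C1C/C=C\CC
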